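**Retrosynthetic overview**

1. Larreantin is traced back (phenols as benzyl ethers, quinone by oxidative demethylation at C1 and C4) to a 1,2,4-trimethoxynaphthalene carrying C6–CH2Ar, C7–CH3 and C8–Ar.
2. The strategy rests on ring B: the C7 methyl carbon and the C6 benzylic carbon are ortho neighbours and can be joined through one oxygen as a five-membered lactone C7–C(=O)–O–CH(Ar)–C6, so both alkyl groups derive from that lactone by C–O reduction.
3. The lactone is cut at C6–C7 and C8–C8a (intramolecular dehydro-Diels–Alder). Ring A comes intact from a 2,4,5-trimethoxyphenyl alkyne, whose one ortho carbon without OMe becomes C8a.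
4. The ester precursor comes from a propargylic alcohol (trimethoxyphenylacetylide plus O-benzylvanillin) and an arylpropiolic acid; both alkynes come from aldehydes by Ohira–Bestmann homologation.
5. Ring order: ring A is bought; ring B and the lactone ring form together in the key step; the lactone ring is then opened and erased; ring A is oxidised to the quinone last.

Key step: step 6

Remark: every compound carrying the carbinol stereocentre is racemic (one enantiomer is drawn in the SMILES); the centre is removed in step 8 and the target is achiral.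
Remark: O-benzylvanillin is taken as a purchased material (otherwise one step from vanillin with BnBr/K2CO3).
Remark: locants C1–C8a in the text are those of the naphthoquinone core of the target (C2 OMe, C6 benzyl, C7 methyl, C8 aryl).

**Route**

Step 1
Reactants: 1 asaraldehyde (2,4,5-trimethoxybenzaldehyde); 2 dimethyl (1-diazo-2-oxopropyl)phosphonate
Product: 3 (2,4,5-trimethoxyphenyl)acetylene
Conditions: K2CO3, MeOH, 0 °C to rt
Reagents that add atoms: dimethyl (1-diazo-2-oxopropyl)phosphonate (compound 2), COP(=O)(OC)C(=[N+]=[N-])C(C)=O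
Why: Seyferth–Gilbert homologation in the Ohira–Bestmann variant turns the non-enolisable aryl aldehyde into the terminal alkyne under mild basic conditions that the methyl ethers tolerate.

Step 2
Reactants: 4 O-benzylvanillin (4-benzyloxy-3-methoxybenzaldehyde); 2 dimethyl (1-diazo-2-oxopropyl)phosphonate
Product: 5 (4-benzyloxy-3-methoxyphenyl)acetylene
Conditions: K2CO3, MeOH, 0 °C to rt
Reagents that add atoms: dimethyl (1-diazo-2-oxopropyl)phosphonate (compound 2), COP(=O)(OC)C(=[N+]=[N-])C(C)=O
Why: The same Ohira–Bestmann homologation; the benzyl ether is inert to K2CO3/MeOH.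

Step 3
Reactants: 5 (4-benzyloxy-3-methoxyphenyl)acetylene
Product: 7 (4-benzyloxy-3-methoxyphenyl)propiolic acid, via lithium acetylide 6 (not isolated)
Conditions: n-BuLi, THF, −78 °C; CO2 (g), −78 to 0 °C; then 1 M HCl, 0 °C
Reagents that add atoms: carbon dioxide, O=C=O
Why: Deprotonation of the terminal alkyne followed by carboxylation of the lithium acetylide is the standard route to arylpropiolic acids, and the cold acidic work-up avoids decarboxylation.

Step 4
Reactants: 3 (2,4,5-trimethoxyphenyl)acetylene; 4 O-benzylvanillin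
Product: 9 rac-1-(4-benzyloxy-3-methoxyphenyl)-3-(2,4,5-trimethoxyphenyl)prop-2-yn-1-ol, via lithium acetylide 8 (not isolated)
Conditions: n-BuLi, THF, −78 °C; then 4, −78 to 0 °C; H2O quench
Reagents that add atoms: none
Why: 1,2-Addition of a lithium acetylide to a non-enolisable aryl aldehyde; the carbinol centre forms without control (racemate), which is acceptable because it is removed in step 8, and the non-acidic quench protects the ionisation-prone alcohol.

Step 5
Reactants: 9 rac-1-(4-benzyloxy-3-methoxyphenyl)-3-(2,4,5-trimethoxyphenyl)prop-2-yn-1-ol; 7 (4-benzyloxy-3-methoxyphenyl)propiolic acid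
Product: 11 rac-1-(4-benzyloxy-3-methoxyphenyl)-3-(2,4,5-trimethoxyphenyl)prop-2-yn-1-yl 3-(4-benzyloxy-3-methoxyphenyl)prop-2-ynoate, via O-acylisourea 10 (not isolated)
Conditions: DCC, DMAP (cat.), CH2Cl2, −10 to 0 °C; Et3N-deactivated silica
Reagents that add atoms: none
Why: Steglich esterification: DCC activates the acid as O-acylisourea 10 and catalytic DMAP passes the acyl group to the hindered secondary alcohol under cold, neutral conditions that do not ionise the doubly activated propargylic carbinol.

Step 6
Reactants: 11 rac-1-(4-benzyloxy-3-methoxyphenyl)-3-(2,4,5-trimethoxyphenyl)prop-2-yn-1-yl 3-(4-benzyloxy-3-methoxyphenyl)prop-2-ynoate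
Product: 13 arylnaphthalene lactone rac-3,9-bis(4-benzyloxy-3-methoxyphenyl)-5,7,8-trimethoxynaphtho[2,3-c]furan-1(3H)-one, via cyclic allene 12 (not isolated)
Conditions: o-xylene (0.01 M), BHT (0.1 equiv), 2,6-di-tert-butyl-4-methylpyridine (0.2 equiv), 150 °C, sealed tube, Ar
Reagents that add atoms: none
Why: This is the thermal intramolecular dehydro-Diels–Alder reaction of an aryl propargyl arylpropiolate, a known entry to arylnaphthalene lactones: the ynoate triple bond (C7≡C8, 2π) adds across the ring A arylalkyne (C8a=C4a–C5≡C6, 4π) to give the strained 1,2,4-cyclohexatriene 12, which aromatises by transfer of the C8a hydrogen to C5. Ring B (six-membered carbocycle) closes by the [4+2] event through the new C6–C7 and C8–C8a bonds, and the five-membered lactone closes in the same event through C6–C7, the O–C(=O) unit being the three-atom tether of a fused-mode cycloaddition. No lasting stereocentre is made: the sp3 C8a of 12 is erased on aromatisation and the racemic carbinol carbon is a spectator. The step needs periselectivity (ring A alkyne as the 4π partner, not the guaiacyl arylpropiolate) and site selectivity on ring A; the first should follow from normal electron demand (the 2,4,5-trimethoxyphenyl alkyne is the most electron-rich enyne and the conjugated ynoate the only electron-poor 2π unit) and from the clash the reverse mode would create between an ortho-methoxylated pendant aryl and the arylated lactone carbon, the second from the OMe group that blocks the other ortho carbon so that only C8a can bond to C8. Because the ester dictates which alkyne termini meet, the guaiacyl group can only end on C8 and the carboxyl and carbinol carbons on C7 and C6. High dilution in a non-polar solvent with a hindered pyridine is chosen to keep the propargylic C–O bond from ionising before cyclisation.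

Step 7
Reactants: 13 arylnaphthalene lactone
Product: 14 rac-(4-benzyloxy-3-methoxyphenyl)[4-(4-benzyloxy-3-methoxyphenyl)-3-(hydroxymethyl)-5,6,8-trimethoxynaphthalen-2-yl]methanol
Conditions: LiAlH4, THF, 0 °C to rt
Reagents that add atoms: none
Why: Hydride reduction of the aryl lactone to the diol; aryl ethers are inert to LiAlH4 and the carbinol centre is untouched.

Step 8
Reactants: 14 rac-diol
Product: 16 [1-(4-benzyloxy-3-methoxyphenyl)-3-(4-benzyloxy-3-methoxybenzyl)-5,7,8-trimethoxynaphthalen-2-yl]methanol, via dihydronaphthofuran 15 (not isolated)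
Conditions: Et3SiH (3 equiv), CF3CO2H (5 equiv), CH2Cl2, 0 °C
Reagents that add atoms: none
Why: Ionic hydrogenation: acid ionises only the doubly benzylic carbinol (cation stabilised by the para-benzyloxy ring and by the C2/C4 methoxy groups through C6), the neighbouring CH2OH traps it reversibly as cyclic ether 15, and Et3SiH drains this equilibrium by irreversible hydride transfer, while the primary C7 carbinol is too poor a cation precursor to react at 0 °C.

Step 9
Reactants: 16 [1-(4-benzyloxy-3-methoxyphenyl)-3-(4-benzyloxy-3-methoxybenzyl)-5,7,8-trimethoxynaphthalen-2-yl]methanol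
Product: 17 benzylic bromide 3-(4-benzyloxy-3-methoxybenzyl)-1-(4-benzyloxy-3-methoxyphenyl)-2-(bromomethyl)-5,7,8-trimethoxynaphthalene
Conditions: CBr4, PPh3, CH2Cl2, 0 °C; short silica plug, used at once
Reagents that add atoms: carbon tetrabromide, BrC(Br)(Br)Br
Why: Appel reaction converts the primary benzylic alcohol into the bromide under neutral conditions, so no free benzylic cation arises that could close onto the adjacent benzyl ring.

Step 10
Reactants: 17 benzylic bromide
Product: 18 methylnaphthalene 3-(4-benzyloxy-3-methoxybenzyl)-1-(4-benzyloxy-3-methoxyphenyl)-5,7,8-trimethoxy-2-methylnaphthalene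
Conditions: LiBHEt3, THF, 0 °C
Reagents that add atoms: none
Why: SN2 displacement of the primary benzylic bromide by the strongly nucleophilic hydride of LiBHEt3 gives the C7 methyl group; aryl ethers are inert at 0 °C.

Step 11
Reactants: 18 methylnaphthalene
Product: 19 di-O-benzyllarreantin [6-(4-benzyloxy-3-methoxybenzyl)-8-(4-benzyloxy-3-methoxyphenyl)-2-methoxy-7-methylnaphthalene-1,4-dione]
Conditions: (NH4)2Ce(NO3)6 (2.2 equiv), MeCN/H2O, 0 °C
Reagents that add atoms: water, O
Why: Oxidative demethylation of a 1,4-dimethoxyarene by tetravalent cerium: the 1,2,4-trimethoxynaphthalene is by far the most easily oxidised ring, its radical cation takes up water at C1 and C4 with loss of two methanol molecules to give the para-quinone, and the C2 methoxy group stays as the vinylogous ester.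

Step 12
Reactants: 19 di-O-benzyllarreantin
Product: 21 larreantin, via hydroquinone 20 (not isolated)
Conditions: H2 (1 atm), Pd/C, EtOAc/MeOH, rt; filter; then air, rt
Reagents that add atoms: none
Why: Hydrogenolysis of both aryl benzyl ethers over palladium also reduces the quinone to hydroquinone 20, and the electron-rich 2-methoxynaphthalene-1,4-diol autoxidises back to the quinone in air.

**Compound list**

1 | 2,4,5-trimethoxybenzaldehyde (asaraldehyde) | COc1cc(OC)c(C=O)cc1OC | starting material
2 | dimethyl (1-diazo-2-oxopropyl)phosphonate | COP(=O)(OC)C(=[N+]=[N-])C(C)=O | starting material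
3 | (2,4,5-trimethoxyphenyl)acetylene (1-ethynyl-2,4,5-trimethoxybenzene) | COc1cc(OC)c(C#C)cc1OC | intermediate
4 | O-benzylvanillin (4-benzyloxy-3-methoxybenzaldehyde) | COc1cc(C=O)ccc1OCc1ccccc1 | starting material
5 | (4-benzyloxy-3-methoxyphenyl)acetylene | COc1cc(C#C)ccc1OCc1ccccc1 | intermediate
6 | lithium (4-benzyloxy-3-methoxyphenyl)acetylide | [Li]C#Cc1ccc(OCc2ccccc2)c(OC)c1 | intermediate (not isolated)
7 | 3-(4-benzyloxy-3-methoxyphenyl)prop-2-ynoic acid | COc1cc(C#CC(=O)O)ccc1OCc1ccccc1 | intermediate
8 | lithium (2,4,5-trimethoxyphenyl)acetylide | [Li]C#Cc1cc(OC)c(OC)cc1OC | intermediate (not isolated)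
9 | rac-1-(4-benzyloxy-3-methoxyphenyl)-3-(2,4,5-trimethoxyphenyl)prop-2-yn-1-ol (one enantiomer drawn) | COc1cc(OC)c(C#C[C@@H](O)c2ccc(OCc3ccccc3)c(OC)c2)cc1OC | intermediate
10 | O-acylisourea of acid 7 with N,N'-dicyclohexylcarbodiimide | COc1cc(C#CC(=O)OC(=NC2CCCCC2)NC2CCCCC2)ccc1OCc1ccccc1 | intermediate (not isolated)
11 | rac-1-(4-benzyloxy-3-methoxyphenyl)-3-(2,4,5-trimethoxyphenyl)prop-2-yn-1-yl 3-(4-benzyloxy-3-methoxyphenyl)prop-2-ynoate (one enantiomer drawn) | COc1cc(OC)c(C#C[C@@H](OC(=O)C#Cc2ccc(OCc3ccccc3)c(OC)c2)c2ccc(OCc3ccccc3)c(OC)c2)cc1OC | intermediate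
12 | cyclic allene (1,2,4-cyclohexatriene in ring B, sp3 C8a–H, configuration at C8a undefined; both epimers aromatise to 13) | COC1=C(OC)C=C(OC)C2=C=C3[C@H](c4ccc(OCc5ccccc5)c(OC)c4)OC(=O)C3=C(c3ccc(OCc4ccccc4)c(OC)c3)C12 | intermediate (not isolated)
13 | rac-3,9-bis(4-benzyloxy-3-methoxyphenyl)-5,7,8-trimethoxynaphtho[2,3-c]furan-1(3H)-one (one enantiomer drawn) | COc1cc(OC)c2cc3c(c(-c4ccc(OCc5ccccc5)c(OC)c4)c2c1OC)C(=O)O[C@H]3c1ccc(OCc2ccccc2)c(OC)c1 | intermediate
14 | rac-(4-benzyloxy-3-methoxyphenyl)[4-(4-benzyloxy-3-methoxyphenyl)-3-(hydroxymethyl)-5,6,8-trimethoxynaphthalen-2-yl]methanol (one enantiomer drawn) | COc1cc(OC)c2cc([C@@H](O)c3ccc(OCc4ccccc4)c(OC)c3)c(CO)c(-c3ccc(OCc4ccccc4)c(OC)c3)c2c1OC | intermediate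
15 | rac-1,4-bis(4-benzyloxy-3-methoxyphenyl)-5,6,8-trimethoxy-1,3-dihydronaphtho[2,3-c]furan (one enantiomer drawn) | COc1cc(OC)c2cc3c(c(-c4ccc(OCc5ccccc5)c(OC)c4)c2c1OC)CO[C@H]3c1ccc(OCc2ccccc2)c(OC)c1 | intermediate (not isolated)
16 | [1-(4-benzyloxy-3-methoxyphenyl)-3-(4-benzyloxy-3-methoxybenzyl)-5,7,8-trimethoxynaphthalen-2-yl]methanol | COc1cc(OC)c2cc(Cc3ccc(OCc4ccccc4)c(OC)c3)c(CO)c(-c3ccc(OCc4ccccc4)c(OC)c3)c2c1OC | intermediate
17 | 3-(4-benzyloxy-3-methoxybenzyl)-1-(4-benzyloxy-3-methoxyphenyl)-2-(bromomethyl)-5,7,8-trimethoxynaphthalene | COc1cc(OC)c2cc(Cc3ccc(OCc4ccccc4)c(OC)c3)c(CBr)c(-c3ccc(OCc4ccccc4)c(OC)c3)c2c1OC | intermediate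
18 | 3-(4-benzyloxy-3-methoxybenzyl)-1-(4-benzyloxy-3-methoxyphenyl)-5,7,8-trimethoxy-2-methylnaphthalene | COc1cc(OC)c2cc(Cc3ccc(OCc4ccccc4)c(OC)c3)c(C)c(-c3ccc(OCc4ccccc4)c(OC)c3)c2c1OC | intermediate
19 | 6-(4-benzyloxy-3-methoxybenzyl)-8-(4-benzyloxy-3-methoxyphenyl)-2-methoxy-7-methylnaphthalene-1,4-dione (di-O-benzyllarreantin) | COC1=CC(=O)c2cc(Cc3ccc(OCc4ccccc4)c(OC)c3)c(C)c(-c3ccc(OCc4ccccc4)c(OC)c3)c2C1=O | intermediate
20 | 6-(4-hydroxy-3-methoxybenzyl)-8-(4-hydroxy-3-methoxyphenyl)-2-methoxy-7-methylnaphthalene-1,4-diol | COc1cc(O)c2cc(Cc3ccc(O)c(OC)c3)c(C)c(-c3ccc(O)c(OC)c3)c2c1O | intermediate (not isolated)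
21 | larreantin, 6-(4-hydroxy-3-methoxybenzyl)-8-(4-hydroxy-3-methoxyphenyl)-2-methoxy-7-methylnaphthalene-1,4-dione | COC1=CC(=O)c2cc(Cc3ccc(O)c(OC)c3)c(C)c(-c3ccc(O)c(OC)c3)c2C1=O | target

**Step count and risks**

Total steps: 12. Longest linear sequence: 10 steps (steps 1, 4, 5–12 from aldehyde 1; equally steps 2, 3, 5–12 from aldehyde 4).

Steps most likely to fail:

1. Step 6 (key cycloaddition). The cycloaddition may take the wrong periselectivity, with the guaiacyl ring of the arylpropiolate serving as the 4π partner. Bond formation at C8a, which is flanked by a methoxy group and ends peri to the new aryl group, may also be slow enough that heterolysis of the propargylic ester competes. Fallback, setting out from propargylic alcohol 9: esterification with propiolic acid (DCC, CH2Cl2, −20 °C) would give the terminal propiolate ester F1. Bromination of its terminal alkyne with N-bromosuccinimide and catalytic AgNO3 in acetone would give the 3-bromopropiolate ester F2. Heating F2 under the step 6 conditions leaves ring A as the only possible 4π unit, since no second aryl alkyne is present, and would give the 9-bromo lactone F3 (bromine on C8 of the naphthalene). Suzuki–Miyaura coupling of F3 with purchased (4-benzyloxy-3-methoxyphenyl)boronic acid (Pd(OAc)2, SPhos, K3PO4, toluene/H2O, 90 °C) would install the C8 aryl group and return to the route at lactone 13.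

2. Step 8 (ionic hydrogenation beside a free primary benzylic alcohol). The acid may also ionise the C7 carbinol, leading to Friedel–Crafts ring closure onto the neighbouring benzyl ring, or the reduction may stall at the cyclic ether. Fallback, setting out from lactone 13: electron-transfer cleavage of the doubly benzylic C–O bond with Zn dust in aqueous NaOH/pyridine at reflux (the classical reduction of 3-arylphthalides, no cation involved) would give the 6-benzyl naphthoic acid F4. LiAlH4 reduction of F4 in THF then gives the primary alcohol and returns to the route at 16.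

3. Step 11 (cerium oxidation). Over-oxidation may occur: the oxidant may attack the benzyl-protected guaiacyl rings or the diarylmethane CH2, or demethylate at C1/C2 to the ortho-quinone; the final hydrogenolysis through a hydroquinone adds a second hazard. Fallback, setting out from 18: hydrogenolysis (H2, Pd/C, EtOAc) before any quinone is present would give the bisphenol F5. Acetylation (Ac2O, pyridine) would give the bis-acetate F6, whose acetoxy-bearing rings are deactivated toward one-electron oxidation. (NH4)2Ce(NO3)6 in MeCN/H2O at 0 °C would then give the quinone bis-acetate F7. Acid-catalysed methanolysis of F7 (catalytic AcCl in MeOH, rt, where any exchange at the C2 methoxy group is degenerate) returns to the route at the target 21.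

**Further compounds**

F1 | step 6 | rac-1-(4-benzyloxy-3-methoxyphenyl)-3-(2,4,5-trimethoxyphenyl)prop-2-yn-1-yl prop-2-ynoate | COc1cc(OC)c(C#C[C@@H](OC(=O)C#C)c2ccc(OCc3ccccc3)c(OC)c2)cc1OC
F2 | step 6 | rac-1-(4-benzyloxy-3-methoxyphenyl)-3-(2,4,5-trimethoxyphenyl)prop-2-yn-1-yl 3-bromoprop-2-ynoate | COc1cc(OC)c(C#C[C@@H](OC(=O)C#CBr)c2ccc(OCc3ccccc3)c(OC)c2)cc1OC
F3 | step 6 | rac-3-(4-benzyloxy-3-methoxyphenyl)-9-bromo-5,7,8-trimethoxynaphtho[2,3-c]furan-1(3H)-one | COc1cc(OC)c2cc3c(c(Br)c2c1OC)C(=O)O[C@H]3c1ccc(OCc2ccccc2)c(OC)c1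
F4 | step 8 | 3-(4-benzyloxy-3-methoxybenzyl)-1-(4-benzyloxy-3-methoxyphenyl)-5,7,8-trimethoxy-2-naphthoic acid | COc1cc(OC)c2cc(Cc3ccc(OCc4ccccc4)c(OC)c3)c(C(=O)O)c(-c3ccc(OCc4ccccc4)c(OC)c3)c2c1OC
F5 | step 11 | 3-(4-hydroxy-3-methoxybenzyl)-1-(4-hydroxy-3-methoxyphenyl)-5,7,8-trimethoxy-2-methylnaphthalene | COc1cc(OC)c2cc(Cc3ccc(O)c(OC)c3)c(C)c(-c3ccc(O)c(OC)c3)c2c1OC
F6 | step 11 | bis-acetate of F5 | COc1cc(OC)c2cc(Cc3ccc(OC(C)=O)c(OC)c3)c(C)c(-c3ccc(OC(C)=O)c(OC)c3)c2c1OC
F7 | step 11 | di-O-acetyllarreantin | COC1=CC(=O)c2cc(Cc3ccc(OC(C)=O)c(OC)c3)c(C)c(-c3ccc(OC(C)=O)c(OC)c3)c2C1=O
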